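## The problem

The target is a resveratrol trimer in which two trans-2-aryl-2,3-dihydrobenzofurans are joined head to tail: C3 of the ring A dihydrobenzofuran is bonded to C6' of ring B, the benzo ring of the second dihydrobenzofuran, and ring A carries an (E)-4-hydroxystyryl group on C6. The central task is to make the sp3–sp2 bond C3–C6' and the fully substituted ring B around it without losing the configuration of the diarylmethine carbon C3. There are four stereocentres, (2S,3S) and (2'S,3'S). Within each furan the trans arrangement is the more stable one, so one centre of a pair can be relayed from the other (C3 from C2, C2' from C3' on ring closure), but the two pairs are insulated by ring B and each needs its own source of absolute configuration. The sensitive parts are the electron-rich stilbene (electrophiles, oxidants, hydrogenation), the benzylic C2–O and C2'–O bonds para to an oxygenated aryl group (ionisation under acid, quinone methide formation once the para phenol is free) and the seven phenols. These argue for methyl ethers to the end, a late entry of the stilbene and a neutral union of the halves. The enabling feature is ring B: a benzene with four different substituents in a 1,2,3,5 array (O1' on C7a', C3' on C3a', hydroxyl on C4', C3 of the other unit on C6', hydrogen on C5' and C7'), which is the pattern of the phenol formed from a 3-substituted cyclobutenone and a 1-siloxyalkyne. Once both ring B oxygens are free they are related by rotation about the C3'–C3a' bond, so closing the second furan raises no regiochemical question.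

## Retrosynthesis

**Phenols and second furan (35 ⇒ 34 ⇒ 33 ⇒ 32).** The six O–CH3 bonds of 35 are cut last, leading to hexamethyl ether 34. In 34 the O1'–C2' bond is cut to give the open-chain triol 33. This is preferred to cutting C2'–C3' or C3'–C3a', which would destroy the C3' centre that the open chain carries safely. The forward step must close a five-membered ether at a para-methoxybenzylic carbinol with inversion, so the carbinol of 33 must be R (syn to the aryl group on C3'). Triol 33 comes from the bis-silyl ether 32 by fluoride.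

**Stilbene (32 ⇒ 30 + 31).** The C6–alkene bond is cut to aryl triflate 30 and (E)-alkenylboronic acid 31. Placing this cut after the union means that no step before it has to tolerate the stilbene: not the hypervalent iodine oxidant, not dichloroketene, not the ketenes of the key step. The forward reaction is a cross-coupling that must tolerate a free phenol and two silyl ethers.

**Ring B (30 ⇒ 12 + 25).** The bonds C3a'–C4' and C7'–C7a' are cut, which dissolves ring B into cyclobutenone 12 (fragment 1) and siloxyalkyne 25 (fragment 2). The neighbouring cuts C3–C6' or C3'–C3a' would ask for aryl–alkyl coupling at a secondary benzylic carbon with a β-oxygen, where β-elimination and loss of configuration threaten. Here the trimer-sized 30 falls into two halves of similar size, each with two finished stereocentres. The forward reaction must be neutral and must place the alkyne substituent between the two oxygens.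

**Cyclobutenone (12 ⇒ 11 ⇒ 10 ⇒ 8).** The four-membered ring of 12 is cut at the two bonds formed by ketene–alkyne cycloaddition, giving terminal alkyne 10 and dichloroketene; the chlorines of adduct 11 are removed reductively. Alkyne 10 is the one-carbon homologue of ester 8, reached through aldehyde 9. The carboxyl carbon of 8 thereby becomes C6' of ring B. The forward steps must spare the aryl triflate and the benzylic ether; C3 can only equilibrate toward the favoured trans isomer.

**First dihydrobenzofuran (8 ⇒ 7 ⇒ 5 + 6; 5 ⇒ 3 ⇒ 2 ⇒ 1).** The C3–C3a bond of 8 is traced to the C4–C4a bond of flavanone 7 by an oxidative 1,2-aryl shift that relays C3 from C2. The C2–aryl bond of 7 is cut to chromone 5 and boronic acid 6, so the single stereocentre is set by catalysis. Chromone 5 comes from acetophenone 3 through enaminone 4, and 3 from the commercial triol 1 by selective triflation (2) and methylation. The triflate is placed early because it distinguishes the two ring A oxygens and later serves as the handle for 31.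

**Siloxyalkyne (25 ⇒ 24 ⇒ 22 ⇒ 21 ⇒ 20 ⇒ 19 ⇒ 16 + 17; 16 ⇒ 13 + 14).** The O–Si bond of 25 is cut to ynolate 24, which is traced by a 1,2-shift through enolate 23 to dibromomethyl ketone 22. Ketone 22 is Weinreb amide 21 plus one carbon. Amide 21 comes from 20 and aldol adduct 19, whose C2–C3 bond is cut to imide 16 and aldehyde 17; 16 is made from acid 13 and auxiliary 14 through anhydride 15. The aldol, through boron enolate 18, must deliver the syn (2R,3R) isomer. The later steps must not enolise the α-aryl carbonyl centre that becomes C3'.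

## Roads not taken

**Alternative 1:** The cut runs through both furan C2–C3 bonds at the benzofuran oxidation level. Forward, TiCl3 and zinc dust (low-valent titanium) would couple each diaryl ketone carbonyl of bis(keto ester) A2 with the carbonyl of the neighbouring aryl 4-methoxybenzoate. This closes both furans at once and gives bis(benzofuran) A1, in which a silyloxymethyl group stands in for the styryl carbons.
- Merits: A2 is achiral and assembled by acylations; two rings form in one operation; no ketene chemistry is needed.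
- Weak points: A1 is flat, so all four stereocentres must then be made by reducing two tetrasubstituted diaryl furan double bonds. Catalytic hydrogenation of such systems favours cis, ionic reduction gives trans but racemic, and nothing relates the sense of one reduction to the other. The stilbene can only follow the reductions (deprotection, oxidation, olefination), and both couplings occur next to two ortho substituents.
- Comparison: Alternative 1 is better in early convergence and in the simplicity of its intermediates. The chosen plan sets against this a defined origin for every stereocentre and an endgame in which nothing has to be reduced.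

**Alternative 2:** The cut is the C3–C3a bond of the ring A dihydrobenzofuran, traced to a flavanone. Forward, PhI(OAc)2 with trimethyl orthoformate and H2SO4 would convert (S)-flavanone A4 into ester A3 by migration of the ring A carbon from the carbonyl carbon to the neighbouring methylene carbon, contracting the pyranone to the dihydrofuran.
- Merits: one step; C3 is relayed from C2; the triflate handle for the styryl group survives.
- Weak points: as a plan for the whole molecule it places a carboxyl carbon on C3 where the target has ring B. It cannot be repeated for the second dihydrobenzofuran, whose C3' carries an aryl group and whose benzo ring does not yet exist. A decarboxylative arylation would need the second dihydrobenzofuran complete beforehand.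
- Comparison: for the first dihydrobenzofuran this road is as good as any, and the chosen plan uses it unchanged (A4 and A3 are compounds 7 and 8). What the chosen plan adds is a use for the carboxyl carbon as C6' of ring B, at the cost of the three steps from 8 to 12 (6–8).

**Alternative 3:** The cut is C3a–C4 and C5–C6 of ring A. Forward, the trans-dihydrofuro[3,2-c]pyran-4-one A6, already carrying the second dihydrobenzofuran and the styryl group, would undergo a Diels–Alder reaction with 1,1-dimethoxyethene A7 across pyrone C3 and C6. Extrusion of the lactone bridge and loss of one methoxy group would aromatise the adduct to heptamethyl ether A5.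
- Merits: A5 is one demethylation from the target; the ketene acetal sets the C4 oxygen and the regiochemistry; ring B needs no protecting-group differentiation.
- Weak points: the pyrone of A6 is oxygen-substituted at C4 and therefore electron-rich, a poor partner for an electron-rich dienophile, so forcing temperatures are expected. The styryl group extends the diene and offers a competing site of addition. A6 itself needs a trans-2,3-disubstituted dihydrofuran fused to the pyrone with absolute control; the usual oxidative radical (3+2) annulation onto a pyrone is racemic, so the stereochemical problem is moved rather than solved.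
- Comparison: Alternative 3 has the shorter endgame, which is better than the four steps after the union in the chosen plan. The chosen plan sets against this an electronically matched ring-forming step (electrophilic ketene, nucleophilic siloxyalkyne) and two fragments whose stereocentres come from reactions of known absolute sense.

Key step: step 15

Assumption: (R)-t-BuPyOx is taken to give the 2S flavanone in step 4 by analogy with the facial sense known for cyclic enones; if the sense is opposite, the antipodal ligand is used with no other change.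

## Route

Step 1
Reactants: 1 2',4',6'-trihydroxyacetophenone
Product: 2 4-acetyl-3,5-dihydroxyphenyl trifluoromethanesulfonate
Conditions: PhNTf2 (1.0 equiv), K2CO3 (1.05 equiv), acetone, 0 °C → rt
Reagents that add atoms: N-phenylbis(trifluoromethanesulfonimide), O=S(=O)(N(c1ccccc1)S(=O)(=O)C(F)(F)F)C(F)(F)F
Why: Chemoselective phenol O-triflation: the 4'-hydroxyl, para to the acetyl group, is the most acidic and least hindered, while the 2'- and 6'-hydroxyls are engaged with or shielded by the carbonyl, so one equivalent of the mild reagent should sulfonylate C4'–OH only.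

Step 2
Reactants: 2 4-acetyl-3,5-dihydroxyphenyl trifluoromethanesulfonate
Product: 3 4-acetyl-3-hydroxy-5-methoxyphenyl trifluoromethanesulfonate
Conditions: MeI (1.1 equiv), K2CO3, acetone, rt
Reagents that add atoms: iodomethane, CI
Why: Williamson mono-methylation of one of two equivalent ortho hydroxyls; the remaining hydroxyl is locked in a chelate with the carbonyl and reacts much more slowly, so the reaction should stop at the mono-ether.

Step 3
Reactants: 3 4-acetyl-3-hydroxy-5-methoxyphenyl trifluoromethanesulfonate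
Product: 5 5-methoxy-4-oxo-4H-chromen-7-yl trifluoromethanesulfonate, via enaminone 4 (not isolated)
Conditions: Me2NCH(OMe)2, toluene, 90 °C; then conc. HCl, CH2Cl2, rt
Reagents that add atoms: N,N-dimethylformamide dimethyl acetal, COC(OC)N(C)C
Why: Standard chromone synthesis: condensation of the methyl ketone with the amide acetal gives the enaminone, and acid promotes conjugate addition of the chelated phenol with loss of dimethylamine; the aryl triflate tolerates both stages.

Step 4
Reactants: 5 5-methoxy-4-oxo-4H-chromen-7-yl trifluoromethanesulfonate; 6 4-methoxyphenylboronic acid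
Product: 7 (S)-5-methoxy-2-(4-methoxyphenyl)-4-oxochroman-7-yl trifluoromethanesulfonate
Conditions: Pd(OCOCF3)2 (5 mol %), (R)-4-tert-butyl-2-(pyridin-2-yl)-4,5-dihydrooxazole ((R)-t-BuPyOx, 6 mol %), NH4PF6 (30 mol %), H2O (5 equiv), ClCH2CH2Cl, 60 °C
Reagents that add atoms: none
Why: Enantioselective conjugate addition of an arylboronic acid to a chromone with a cationic divalent palladium pyridine–oxazoline catalyst; C2 is set by the ligand. The cycle stays at divalent palladium (transmetalation, insertion, protonolysis), so the aryl triflate is untouched, and the base-free medium avoids opening of the flavanone to the chalcone.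

Step 5
Reactants: 7 (S)-5-methoxy-2-(4-methoxyphenyl)-4-oxochroman-7-yl trifluoromethanesulfonate
Product: 8 methyl (2S,3S)-4-methoxy-2-(4-methoxyphenyl)-6-(trifluoromethylsulfonyloxy)-2,3-dihydrobenzofuran-3-carboxylate
Conditions: PhI(OAc)2, HC(OMe)3, conc. H2SO4, rt
Reagents that add atoms: trimethyl orthoformate, COC(OC)OC
Why: Oxidative ring contraction of a flavanone by hypervalent-iodine-mediated 1,2-aryl shift: the enol ether formed with the orthoformate is attacked by iodine at C3 anti to the C2 aryl group, and the ring A carbon antiperiplanar to the C–I bond migrates from C4 to C3 with loss of iodobenzene. C3 is thus set trans to the untouched C2, which is also the thermodynamic arrangement.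

Step 6
Reactants: 8 methyl (2S,3S)-4-methoxy-2-(4-methoxyphenyl)-6-(trifluoromethylsulfonyloxy)-2,3-dihydrobenzofuran-3-carboxylate
Product: 10 (2S,3S)-3-ethynyl-4-methoxy-2-(4-methoxyphenyl)-2,3-dihydrobenzofuran-6-yl trifluoromethanesulfonate, via aldehyde 9 (not isolated)
Conditions: DIBAL-H, CH2Cl2, −78 °C; then MeOH, K2CO3, MeC(O)C(N2)P(O)(OMe)2, −78 °C → rt
Reagents that add atoms: dimethyl (1-diazo-2-oxopropyl)phosphonate, COP(=O)(OC)C(=[N+]=[N-])C(C)=O
Why: One-pot partial reduction and Seyferth–Gilbert homologation with the Ohira–Bestmann reagent, so the α-aryl aldehyde is never isolated. C3 can only equilibrate toward the favoured trans isomer, and base-induced opening of the furan is the reverse of a 5-endo-trig closure and stereoelectronically disfavoured.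

Step 7
Reactants: 10 (2S,3S)-3-ethynyl-4-methoxy-2-(4-methoxyphenyl)-2,3-dihydrobenzofuran-6-yl trifluoromethanesulfonate
Product: 11 (2S,3R)-3-(4,4-dichloro-3-oxocyclobut-1-en-1-yl)-4-methoxy-2-(4-methoxyphenyl)-2,3-dihydrobenzofuran-6-yl trifluoromethanesulfonate
Conditions: Cl3CCOCl, Zn(Cu), Et2O/DME, 25–35 °C
Reagents that add atoms: trichloroacetyl chloride, O=C(Cl)C(Cl)(Cl)Cl
Why: (2+2) Cycloaddition of dichloroketene, generated by zinc dechlorination, with a terminal alkyne; the unsubstituted alkyne carbon bonds to the ketene carbonyl carbon, giving the 3-substituted 4,4-dichlorocyclobutenone. DME ties up ZnCl2, and the substrate contains no alkene to compete (the C3 descriptor changes only through the priority of the CCl2 group).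

Step 8
Reactants: 11 (2S,3R)-3-(4,4-dichloro-3-oxocyclobut-1-en-1-yl)-4-methoxy-2-(4-methoxyphenyl)-2,3-dihydrobenzofuran-6-yl trifluoromethanesulfonate
Product: 12 (2S,3S)-4-methoxy-2-(4-methoxyphenyl)-3-(3-oxocyclobut-1-en-1-yl)-2,3-dihydrobenzofuran-6-yl trifluoromethanesulfonate (fragment 1)
Conditions: Zn, AcOH, TMEDA, EtOH, 0 °C → rt
Reagents that add atoms: none
Why: Reductive dechlorination of the α,α-dichloroketone with zinc in buffered acetic acid, the standard route to 3-substituted cyclobutenones; the amine buffer suppresses double-bond migration and the aryl triflate is inert.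

Step 9
Reactants: 13 3,5-dimethoxyphenylacetic acid; 14 (R)-4-benzyloxazolidin-2-one
Product: 16 (R)-4-benzyl-3-[2-(3,5-dimethoxyphenyl)acetyl]oxazolidin-2-one, via mixed pivalic anhydride 15 (not isolated)
Conditions: t-BuCOCl, Et3N, THF, −20 °C; then 14, LiCl, rt
Reagents that add atoms: none
Why: N-Acylation of the oxazolidinone through the mixed pivalic anhydride with LiCl/Et3N activation; this avoids an arylacetyl chloride and its ketene.

Step 10
Reactants: 16 (R)-4-benzyl-3-[2-(3,5-dimethoxyphenyl)acetyl]oxazolidin-2-one; 17 4-methoxybenzaldehyde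
Product: 19 (R)-4-benzyl-3-[(2R,3R)-2-(3,5-dimethoxyphenyl)-3-hydroxy-3-(4-methoxyphenyl)propanoyl]oxazolidin-2-one, via boron (Z)-enolate 18 (not isolated)
Conditions: n-Bu2BOTf, i-Pr2NEt, CH2Cl2, −78 → 0 °C; then 17, −78 → 0 °C; H2O2, pH 7 buffer, MeOH
Reagents that add atoms: none
Why: Evans syn aldol: the (Z)-boron enolate reacts through a chair Zimmerman–Traxler transition state on the face away from the benzyl group of the auxiliary. This sets both centres as the (2R,3R) syn adduct, the mirror image of the sense known for the (S)-auxiliary.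

Step 11
Reactants: 19 (R)-4-benzyl-3-[(2R,3R)-2-(3,5-dimethoxyphenyl)-3-hydroxy-3-(4-methoxyphenyl)propanoyl]oxazolidin-2-one
Product: 20 (2R,3R)-2-(3,5-dimethoxyphenyl)-3-hydroxy-N-methoxy-3-(4-methoxyphenyl)-N-methylpropanamide
Conditions: MeNHOMe·HCl, AlMe3, CH2Cl2, −20 → 0 °C
Reagents that add atoms: N,O-dimethylhydroxylamine hydrochloride, CNOC.Cl
Why: Aluminium amide transamidation to the Weinreb amide, directed to the exocyclic carbonyl by the aluminium alkoxide of the free β-hydroxyl; low temperature guards against retro-aldol cleavage and auxiliary 14 is recovered.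

Step 12
Reactants: 20 (2R,3R)-2-(3,5-dimethoxyphenyl)-3-hydroxy-N-methoxy-3-(4-methoxyphenyl)-N-methylpropanamide
Product: 21 (2R,3R)-3-(tert-butyldimethylsilyloxy)-2-(3,5-dimethoxyphenyl)-N-methoxy-3-(4-methoxyphenyl)-N-methylpropanamide
Conditions: TBSOTf, 2,6-lutidine, CH2Cl2, −78 → 0 °C
Reagents that add atoms: tert-butyldimethylsilyl trifluoromethanesulfonate, CC(C)(C)[Si](C)(C)OS(=O)(=O)C(F)(F)F
Why: Silylation of a hindered secondary benzylic alcohol with a silyl triflate and a hindered pyridine base, which does not touch the α-aryl centre.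

Step 13
Reactants: 21 (2R,3R)-3-(tert-butyldimethylsilyloxy)-2-(3,5-dimethoxyphenyl)-N-methoxy-3-(4-methoxyphenyl)-N-methylpropanamide
Product: 22 (3R,4R)-1,1-dibromo-4-(tert-butyldimethylsilyloxy)-3-(3,5-dimethoxyphenyl)-4-(4-methoxyphenyl)butan-2-one
Conditions: CH2Br2, LiTMP, THF, −78 °C; then AcOH, −78 °C
Reagents that add atoms: dibromomethane, BrCBr
Why: Addition of dibromomethyllithium to a Weinreb amide: the chelated tetrahedral adduct persists until the cold acidic quench, so a single addition gives the dibromomethyl ketone. Enolisation of the hindered amide is disfavoured by allylic strain, which protects the α-aryl centre.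

Step 14
Reactants: 22 (3R,4R)-1,1-dibromo-4-(tert-butyldimethylsilyloxy)-3-(3,5-dimethoxyphenyl)-4-(4-methoxyphenyl)butan-2-one
Product: 25 (3S,4R)-4-(tert-butyldimethylsilyloxy)-3-(3,5-dimethoxyphenyl)-4-(4-methoxyphenyl)-1-(triisopropylsilyloxy)but-1-yne (fragment 2), via lithium dibromoenolate 23 (not isolated), via lithium ynolate 24 (not isolated)
Conditions: LiHMDS, THF, −78 °C; n-BuLi, −78 → 0 °C; then TIPSOTf, −78 → 0 °C
Reagents that add atoms: triisopropylsilyl trifluoromethanesulfonate, CC(C)[Si](OS(=O)(=O)C(F)(F)F)(C(C)C)C(C)C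
Why: Kowalski ynolate rearrangement: the amide base removes the most acidic proton (CHBr2), bromine–lithium exchange gives a carbenoid, and the alkyl group migrates from the carbonyl carbon to the carbenoid carbon with retention. The bulky silyl triflate then traps the ynolate on oxygen.

Step 15
Reactants: 12 (2S,3S)-4-methoxy-2-(4-methoxyphenyl)-3-(3-oxocyclobut-1-en-1-yl)-2,3-dihydrobenzofuran-6-yl trifluoromethanesulfonate; 25 (3S,4R)-4-(tert-butyldimethylsilyloxy)-3-(3,5-dimethoxyphenyl)-4-(4-methoxyphenyl)-1-(triisopropylsilyloxy)but-1-yne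
Product: 30 (2S,3S)-3-{4-[(1S,2R)-2-(tert-butyldimethylsilyloxy)-1-(3,5-dimethoxyphenyl)-2-(4-methoxyphenyl)ethyl]-3-hydroxy-5-(triisopropylsilyloxy)phenyl}-4-methoxy-2-(4-methoxyphenyl)-2,3-dihydrobenzofuran-6-yl trifluoromethanesulfonate, via vinylketene 26 (not isolated), via cyclobutenone adduct 27 (not isolated), via dienylketene 28 (not isolated), via cyclohexadienone 29 (not isolated)
Conditions: toluene (25 in slight excess), 80 °C → 110 °C
Reagents that add atoms: none
Why: Danheiser benzannulation of a cyclobutenone with a siloxyalkyne, the known route to resorcinol monosilyl ethers. Heating opens 12 by 4-electron electrocyclic ring opening to vinylketene 26; the electron-rich alkyne 25 then adds to the ketene C=C bond in a regioselective (2+2) cycloaddition, its chain-bearing carbon bonding to the ketene carbonyl carbon (C3a'–C4') and its oxygen-bearing carbon to the ketene CH (C7'–C7a'), to give cyclobutenone 27. A second 4-electron opening gives dienylketene 28, and ring B is closed by thermal 6-electron electrocyclisation of 28 to cyclohexadienone 29, which tautomerises to phenol 30. No stereocentre is created: the sp3 carbons of 27 and 29 vanish on aromatisation and the four preformed centres are spectators under neutral heating. The selectivity needed is the regiochemistry of the ketene–alkyne step, which the polarisation of the siloxyalkyne secures, so the chain lands between the new hydroxyl and the silyloxy group and fragment 1 lands meta to both. A slight excess of 25 should keep capture of 26 ahead of ketene dimerisation; the aryl triflate, both silyl ethers and the benzylic ethers are inert to these conditions.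

Step 16
Reactants: 30 (2S,3S)-3-{4-[(1S,2R)-2-(tert-butyldimethylsilyloxy)-1-(3,5-dimethoxyphenyl)-2-(4-methoxyphenyl)ethyl]-3-hydroxy-5-(triisopropylsilyloxy)phenyl}-4-methoxy-2-(4-methoxyphenyl)-2,3-dihydrobenzofuran-6-yl trifluoromethanesulfonate; 31 (E)-2-(4-methoxyphenyl)vinylboronic acid
Product: 32 2-[(1S,2R)-2-(tert-butyldimethylsilyloxy)-1-(3,5-dimethoxyphenyl)-2-(4-methoxyphenyl)ethyl]-5-[(2S,3S)-4-methoxy-2-(4-methoxyphenyl)-6-((E)-4-methoxystyryl)-2,3-dihydrobenzofuran-3-yl]-3-(triisopropylsilyloxy)phenol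
Conditions: Pd(PPh3)4 (5 mol %), K3PO4, 1,4-dioxane/H2O, 80 °C
Reagents that add atoms: none
Why: Suzuki–Miyaura coupling of an unhindered aryl triflate with an (E)-alkenylboronic acid, with retention of alkene geometry; the free phenol and the hindered silyl ethers are tolerated.

Step 17
Reactants: 32 2-[(1S,2R)-2-(tert-butyldimethylsilyloxy)-1-(3,5-dimethoxyphenyl)-2-(4-methoxyphenyl)ethyl]-5-[(2S,3S)-4-methoxy-2-(4-methoxyphenyl)-6-((E)-4-methoxystyryl)-2,3-dihydrobenzofuran-3-yl]-3-(triisopropylsilyloxy)phenol
Product: 33 2-[(1S,2R)-1-(3,5-dimethoxyphenyl)-2-hydroxy-2-(4-methoxyphenyl)ethyl]-5-[(2S,3S)-4-methoxy-2-(4-methoxyphenyl)-6-((E)-4-methoxystyryl)-2,3-dihydrobenzofuran-3-yl]benzene-1,3-diol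
Conditions: TBAF, AcOH, THF, 0 °C → rt
Reagents that add atoms: none
Why: Fluoride desilylation of the aryl triisopropylsilyl ether and the benzylic tert-butyldimethylsilyl ether; the acetic acid buffer keeps the resorcinol from standing as a dianion.

Step 18
Reactants: 33 2-[(1S,2R)-1-(3,5-dimethoxyphenyl)-2-hydroxy-2-(4-methoxyphenyl)ethyl]-5-[(2S,3S)-4-methoxy-2-(4-methoxyphenyl)-6-((E)-4-methoxystyryl)-2,3-dihydrobenzofuran-3-yl]benzene-1,3-diol
Product: 34 (2S,3S)-3-(3,5-dimethoxyphenyl)-6-[(2S,3S)-4-methoxy-2-(4-methoxyphenyl)-6-((E)-4-methoxystyryl)-2,3-dihydrobenzofuran-3-yl]-2-(4-methoxyphenyl)-2,3-dihydrobenzofuran-4-ol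
Conditions: PPh3, DIAD, THF, 0 °C → rt
Reagents that add atoms: none
Why: Mitsunobu cyclodehydration: a ring B phenol displaces the activated benzylic hydroxyl in a 5-exo-tet closure with inversion at C2', turning the syn carbinol into the trans furan. The two phenols are equivalent, and any leakage through the benzylic cation also ends in the more stable trans ring.

Step 19
Reactants: 34 (2S,3S)-3-(3,5-dimethoxyphenyl)-6-[(2S,3S)-4-methoxy-2-(4-methoxyphenyl)-6-((E)-4-methoxystyryl)-2,3-dihydrobenzofuran-3-yl]-2-(4-methoxyphenyl)-2,3-dihydrobenzofuran-4-ol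
Product: 35 (2S,3S)-3-(3,5-dihydroxyphenyl)-6-[(2S,3S)-4-hydroxy-2-(4-hydroxyphenyl)-6-((E)-4-hydroxystyryl)-2,3-dihydrobenzofuran-3-yl]-2-(4-hydroxyphenyl)-2,3-dihydrobenzofuran-4-ol
Conditions: BBr3 (excess), CH2Cl2, −78 → 0 °C; then MeOH/H2O
Reagents that add atoms: none
Why: Lewis acid cleavage of six aryl methyl ethers, the usual last step for stilbenoid oligomers. The styryl group on C6 is remote from the C3 aryl group, so no acid-triggered cyclisation onto the alkene is available, and both trans furans are the thermodynamic isomers.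

## Compound list

1 | 2',4',6'-trihydroxyacetophenone | CC(=O)c1c(O)cc(O)cc1O | starting material
2 | 4-acetyl-3,5-dihydroxyphenyl trifluoromethanesulfonate | CC(=O)c1c(O)cc(OS(=O)(=O)C(F)(F)F)cc1O | intermediate
3 | 4-acetyl-3-hydroxy-5-methoxyphenyl trifluoromethanesulfonate | CC(=O)c1c(O)cc(OS(=O)(=O)C(F)(F)F)cc1OC | intermediate
4 | 4-[(E)-3-(dimethylamino)prop-2-enoyl]-3-hydroxy-5-methoxyphenyl trifluoromethanesulfonate (enaminone) | CN(C)/C=C/C(=O)c1c(O)cc(OS(=O)(=O)C(F)(F)F)cc1OC | intermediate
5 | 5-methoxy-4-oxo-4H-chromen-7-yl trifluoromethanesulfonate | COc1cc(OS(=O)(=O)C(F)(F)F)cc2occc(=O)c12 | intermediate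
6 | 4-methoxyphenylboronic acid | COc1ccc(B(O)O)cc1 | starting material
7 | (S)-5-methoxy-2-(4-methoxyphenyl)-4-oxochroman-7-yl trifluoromethanesulfonate | COc1cc(OS(=O)(=O)C(F)(F)F)cc2O[C@H](c3ccc(OC)cc3)CC(=O)c12 | intermediate
8 | methyl (2S,3S)-4-methoxy-2-(4-methoxyphenyl)-6-(trifluoromethylsulfonyloxy)-2,3-dihydrobenzofuran-3-carboxylate | FC(F)(F)S(=O)(=O)Oc1cc(OC)c2c(c1)O[C@H](c1ccc(OC)cc1)[C@H]2C(=O)OC | intermediate
9 | (2S,3S)-3-formyl-4-methoxy-2-(4-methoxyphenyl)-2,3-dihydrobenzofuran-6-yl trifluoromethanesulfonate (aldehyde) | FC(F)(F)S(=O)(=O)Oc1cc(OC)c2c(c1)O[C@H](c1ccc(OC)cc1)[C@H]2C=O | intermediate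
10 | (2S,3S)-3-ethynyl-4-methoxy-2-(4-methoxyphenyl)-2,3-dihydrobenzofuran-6-yl trifluoromethanesulfonate | FC(F)(F)S(=O)(=O)Oc1cc(OC)c2c(c1)O[C@H](c1ccc(OC)cc1)[C@H]2C#C | intermediate
11 | (2S,3R)-3-(4,4-dichloro-3-oxocyclobut-1-en-1-yl)-4-methoxy-2-(4-methoxyphenyl)-2,3-dihydrobenzofuran-6-yl trifluoromethanesulfonate | FC(F)(F)S(=O)(=O)Oc1cc(OC)c2c(c1)O[C@H](c1ccc(OC)cc1)[C@H]2C1=CC(=O)C1(Cl)Cl | intermediate
12 | (2S,3S)-4-methoxy-2-(4-methoxyphenyl)-3-(3-oxocyclobut-1-en-1-yl)-2,3-dihydrobenzofuran-6-yl trifluoromethanesulfonate (fragment 1) | FC(F)(F)S(=O)(=O)Oc1cc(OC)c2c(c1)O[C@H](c1ccc(OC)cc1)[C@H]2C1=CC(=O)C1 | intermediate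
13 | 3,5-dimethoxyphenylacetic acid | COc1cc(CC(=O)O)cc(OC)c1 | starting material
14 | (R)-4-benzyloxazolidin-2-one | O=C1N[C@H](Cc2ccccc2)CO1 | starting material
15 | (3,5-dimethoxyphenyl)acetic pivalic anhydride | COc1cc(CC(=O)OC(=O)C(C)(C)C)cc(OC)c1 | intermediate
16 | (R)-4-benzyl-3-[2-(3,5-dimethoxyphenyl)acetyl]oxazolidin-2-one | O=C1OC[C@@H](Cc2ccccc2)N1C(=O)Cc1cc(OC)cc(OC)c1 | intermediate
17 | 4-methoxybenzaldehyde | COc1ccc(C=O)cc1 | starting material
18 | (R)-4-benzyl-3-[(Z)-1-(dibutylboryloxy)-2-(3,5-dimethoxyphenyl)vinyl]oxazolidin-2-one (boron enolate) | CCCCB(CCCC)O/C(=C\c1cc(OC)cc(OC)c1)N1C(=O)OC[C@H]1Cc1ccccc1 | intermediate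
19 | (R)-4-benzyl-3-[(2R,3R)-2-(3,5-dimethoxyphenyl)-3-hydroxy-3-(4-methoxyphenyl)propanoyl]oxazolidin-2-one | O=C1OC[C@@H](Cc2ccccc2)N1C(=O)[C@H](c1cc(OC)cc(OC)c1)[C@@H](O)c1ccc(OC)cc1 | intermediate
20 | (2R,3R)-2-(3,5-dimethoxyphenyl)-3-hydroxy-N-methoxy-3-(4-methoxyphenyl)-N-methylpropanamide | CON(C)C(=O)[C@H](c1cc(OC)cc(OC)c1)[C@@H](O)c1ccc(OC)cc1 | intermediate
21 | (2R,3R)-3-(tert-butyldimethylsilyloxy)-2-(3,5-dimethoxyphenyl)-N-methoxy-3-(4-methoxyphenyl)-N-methylpropanamide | CON(C)C(=O)[C@H](c1cc(OC)cc(OC)c1)[C@@H](O[Si](C)(C)C(C)(C)C)c1ccc(OC)cc1 | intermediate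
22 | (3R,4R)-1,1-dibromo-4-(tert-butyldimethylsilyloxy)-3-(3,5-dimethoxyphenyl)-4-(4-methoxyphenyl)butan-2-one | BrC(Br)C(=O)[C@H](c1cc(OC)cc(OC)c1)[C@@H](O[Si](C)(C)C(C)(C)C)c1ccc(OC)cc1 | intermediate
23 | lithium (3R,4R)-1,1-dibromo-4-(tert-butyldimethylsilyloxy)-3-(3,5-dimethoxyphenyl)-4-(4-methoxyphenyl)but-1-en-2-olate | [Li+].[O-]C(=C(Br)Br)[C@H](c1cc(OC)cc(OC)c1)[C@@H](O[Si](C)(C)C(C)(C)C)c1ccc(OC)cc1 | intermediate
24 | lithium (3S,4R)-4-(tert-butyldimethylsilyloxy)-3-(3,5-dimethoxyphenyl)-4-(4-methoxyphenyl)but-1-yn-1-olate | [Li+].[O-]C#C[C@H](c1cc(OC)cc(OC)c1)[C@@H](O[Si](C)(C)C(C)(C)C)c1ccc(OC)cc1 | intermediate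
25 | (3S,4R)-4-(tert-butyldimethylsilyloxy)-3-(3,5-dimethoxyphenyl)-4-(4-methoxyphenyl)-1-(triisopropylsilyloxy)but-1-yne (fragment 2) | CC(C)[Si](OC#C[C@H](c1cc(OC)cc(OC)c1)[C@@H](O[Si](C)(C)C(C)(C)C)c1ccc(OC)cc1)(C(C)C)C(C)C | intermediate
26 | (2S,3S)-4-methoxy-2-(4-methoxyphenyl)-3-(4-oxobuta-1,3-dien-2-yl)-2,3-dihydrobenzofuran-6-yl trifluoromethanesulfonate (vinylketene) | FC(F)(F)S(=O)(=O)Oc1cc(OC)c2c(c1)O[C@H](c1ccc(OC)cc1)[C@H]2C(=C)C=C=O | intermediate
27 | 2-[(1S,2R)-2-(tert-butyldimethylsilyloxy)-1-(3,5-dimethoxyphenyl)-2-(4-methoxyphenyl)ethyl]-4-{1-[(2S,3S)-4-methoxy-2-(4-methoxyphenyl)-6-(trifluoromethylsulfonyloxy)-2,3-dihydrobenzofuran-3-yl]vinyl}-3-(triisopropylsilyloxy)cyclobut-2-en-1-one (C4 of the cyclobutenone unspecified) | FC(F)(F)S(=O)(=O)Oc1cc(OC)c2c(c1)O[C@H](c1ccc(OC)cc1)[C@H]2C(=C)C1C(=O)C([C@H](c3cc(OC)cc(OC)c3)[C@@H](O[Si](C)(C)C(C)(C)C)c3ccc(OC)cc3)=C1O[Si](C(C)C)(C(C)C)C(C)C | intermediate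
28 | (3E)-2-[(1S,2R)-2-(tert-butyldimethylsilyloxy)-1-(3,5-dimethoxyphenyl)-2-(4-methoxyphenyl)ethyl]-5-[(2S,3S)-4-methoxy-2-(4-methoxyphenyl)-6-(trifluoromethylsulfonyloxy)-2,3-dihydrobenzofuran-3-yl]-3-(triisopropylsilyloxy)hexa-1,3,5-trien-1-one (dienylketene) | FC(F)(F)S(=O)(=O)Oc1cc(OC)c2c(c1)O[C@H](c1ccc(OC)cc1)[C@H]2C(=C)/C=C(/O[Si](C(C)C)(C(C)C)C(C)C)C([C@H](c3cc(OC)cc(OC)c3)[C@@H](O[Si](C)(C)C(C)(C)C)c3ccc(OC)cc3)=C=O | intermediate
29 | 2-[(1S,2R)-2-(tert-butyldimethylsilyloxy)-1-(3,5-dimethoxyphenyl)-2-(4-methoxyphenyl)ethyl]-5-[(2S,3S)-4-methoxy-2-(4-methoxyphenyl)-6-(trifluoromethylsulfonyloxy)-2,3-dihydrobenzofuran-3-yl]-3-(triisopropylsilyloxy)cyclohexa-2,4-dien-1-one | FC(F)(F)S(=O)(=O)Oc1cc(OC)c2c(c1)O[C@H](c1ccc(OC)cc1)[C@H]2C1=CC(O[Si](C(C)C)(C(C)C)C(C)C)=C([C@H](c3cc(OC)cc(OC)c3)[C@@H](O[Si](C)(C)C(C)(C)C)c3ccc(OC)cc3)C(=O)C1 | intermediate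
30 | (2S,3S)-3-{4-[(1S,2R)-2-(tert-butyldimethylsilyloxy)-1-(3,5-dimethoxyphenyl)-2-(4-methoxyphenyl)ethyl]-3-hydroxy-5-(triisopropylsilyloxy)phenyl}-4-methoxy-2-(4-methoxyphenyl)-2,3-dihydrobenzofuran-6-yl trifluoromethanesulfonate | FC(F)(F)S(=O)(=O)Oc1cc(OC)c2c(c1)O[C@H](c1ccc(OC)cc1)[C@H]2c1cc(O)c(c(O[Si](C(C)C)(C(C)C)C(C)C)c1)[C@H](c1cc(OC)cc(OC)c1)[C@@H](O[Si](C)(C)C(C)(C)C)c1ccc(OC)cc1 | intermediate
31 | (E)-2-(4-methoxyphenyl)vinylboronic acid | COc1ccc(/C=C/B(O)O)cc1 | starting material
32 | 2-[(1S,2R)-2-(tert-butyldimethylsilyloxy)-1-(3,5-dimethoxyphenyl)-2-(4-methoxyphenyl)ethyl]-5-[(2S,3S)-4-methoxy-2-(4-methoxyphenyl)-6-((E)-4-methoxystyryl)-2,3-dihydrobenzofuran-3-yl]-3-(triisopropylsilyloxy)phenol | COc1ccc(/C=C/c2cc(OC)c3c(c2)O[C@H](c2ccc(OC)cc2)[C@H]3c2cc(O)c(c(O[Si](C(C)C)(C(C)C)C(C)C)c2)[C@H](c2cc(OC)cc(OC)c2)[C@@H](O[Si](C)(C)C(C)(C)C)c2ccc(OC)cc2)cc1 | intermediate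
33 | 2-[(1S,2R)-1-(3,5-dimethoxyphenyl)-2-hydroxy-2-(4-methoxyphenyl)ethyl]-5-[(2S,3S)-4-methoxy-2-(4-methoxyphenyl)-6-((E)-4-methoxystyryl)-2,3-dihydrobenzofuran-3-yl]benzene-1,3-diol | COc1ccc(/C=C/c2cc(OC)c3c(c2)O[C@H](c2ccc(OC)cc2)[C@H]3c2cc(O)c(c(O)c2)[C@H](c2cc(OC)cc(OC)c2)[C@@H](O)c2ccc(OC)cc2)cc1 | intermediate
34 | (2S,3S)-3-(3,5-dimethoxyphenyl)-6-[(2S,3S)-4-methoxy-2-(4-methoxyphenyl)-6-((E)-4-methoxystyryl)-2,3-dihydrobenzofuran-3-yl]-2-(4-methoxyphenyl)-2,3-dihydrobenzofuran-4-ol | COc1ccc(/C=C/c2cc(OC)c3c(c2)O[C@H](c2ccc(OC)cc2)[C@H]3c2cc(O)c3c(c2)O[C@H](c2ccc(OC)cc2)[C@H]3c2cc(OC)cc(OC)c2)cc1 | intermediate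
35 | (2S,3S)-3-(3,5-dihydroxyphenyl)-6-[(2S,3S)-4-hydroxy-2-(4-hydroxyphenyl)-6-((E)-4-hydroxystyryl)-2,3-dihydrobenzofuran-3-yl]-2-(4-hydroxyphenyl)-2,3-dihydrobenzofuran-4-ol | Oc1ccc(/C=C/c2cc(O)c3c(c2)O[C@H](c2ccc(O)cc2)[C@H]3c2cc(O)c3c(c2)O[C@H](c2ccc(O)cc2)[C@H]3c2cc(O)cc(O)c2)cc1 | target

## Step count and least certain steps

Total: 19 steps. Longest linear sequence: 13 steps (steps 1–8 and 15–19, from 1); the fragment 2 branch is 6 steps (9–14).

**Step 15 (key step).** The most likely failure is slow capture of vinylketene 26 by the hindered alkyne 25, which would let the ketene be consumed by dimerisation or by acylating the phenol of 30 as it forms. The fallback sets out from 12 and returns at 27, and from there at 30. It changes the ketene source and separates ketene capture from phenol formation: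
- Heating 12 in wet THF at 80 °C should trap 26 with water as 3-[(2S,3S)-4-methoxy-2-(4-methoxyphenyl)-6-(trifluoromethylsulfonyloxy)-2,3-dihydrobenzofuran-3-yl]but-3-enoic acid F1.
- 1-Chloro-N,N,2-trimethylprop-1-en-1-amine converts F1 under neutral conditions into the acid chloride F2.
- Slow addition of Et3N to F2 and an excess of 25 at 0 °C → rt regenerates 26 by dehydrochlorination, with no phenol present, and the (2+2) cycloaddition should give 27.
- 27 is then heated alone in toluene at 80 °C and should pass to 30 through 28 and 29.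

**Step 13 (with step 14).** The risk is α-deprotonation of the α-aryl amide 21 by the carbenoid or residual amide base, or proton transfer at the benzylic position of 22 before enolisation at CHBr2. Either would epimerise the future C3' or eliminate silanolate. The fallback sets out from 21 and returns at 25 through 24, exposing no carbonyl compound to strong base:
- DIBAL-H at −78 °C should give (2R,3R)-3-(tert-butyldimethylsilyloxy)-2-(3,5-dimethoxyphenyl)-3-(4-methoxyphenyl)propanal F3, used crude.
- Corey–Fuchs olefination (CBr4, PPh3, CH2Cl2, 0 °C) gives (3R,4R)-1,1-dibromo-4-(tert-butyldimethylsilyloxy)-3-(3,5-dimethoxyphenyl)-4-(4-methoxyphenyl)but-1-ene F4.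
- n-BuLi (2 equiv, −78 °C) and aqueous quench give tert-butyl{[(1R,2R)-2-(3,5-dimethoxyphenyl)-1-(4-methoxyphenyl)but-3-yn-1-yl]oxy}dimethylsilane F5.
- LiHMDS converts F5 into its lithium acetylide F6, which lithium tert-butyl peroxide oxidises to ynolate 24; TIPSOTf then gives 25.

**Step 7.** The branched alkyne 10 may add dichloroketene sluggishly while the ketene polymerises, or ZnCl2 may ionise the benzylic C2–O bond. The fallback sets out from 10 and returns at 12, bypassing 11 and step 8. N,N-Dimethylacetamide, Tf2O and 2,4,6-collidine generate the keteniminium salt, whose (2+2) cycloaddition with 10 gives the N,N-dimethyl cyclobut-2-en-1-iminium trifluoromethanesulfonate F7 carrying the dihydrobenzofuran on C3. Aqueous NaHCO3 hydrolyses F7 to 12 without zinc or chlorine.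

**Step 18.** The activated benzylic alcohol may eliminate toward the triarylethene, or react intermolecularly, faster than it closes. The fallback sets out from 33 and returns at 34 by ionising closure: catalytic TsOH in CH2Cl2 at 0 °C generates the para-methoxybenzylic cation, which the neighbouring phenol captures under thermodynamic control to give the trans ring, whatever the carbinol configuration. No new compound is involved.

**Step 19.** Once the para phenols are unmasked, the benzylic C–O bonds may ionise, HBr may add to the stilbene, or cleavage may stop short of six ethers. The fallback sets out from 34 and returns at 35 by nucleophilic demethylation with NaSEt in DMF at 130–150 °C. This is SN2 attack at the methyl groups in a basic medium, where the ring oxygens are not activated as leaving groups by a Lewis acid. No new compound is involved.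

## Further compounds

F1 | step 15 | 3-[(2S,3S)-4-methoxy-2-(4-methoxyphenyl)-6-(trifluoromethylsulfonyloxy)-2,3-dihydrobenzofuran-3-yl]but-3-enoic acid | FC(F)(F)S(=O)(=O)Oc1cc(OC)c2c(c1)O[C@H](c1ccc(OC)cc1)[C@H]2C(=C)CC(=O)O
F2 | step 15 | 3-[(2S,3S)-4-methoxy-2-(4-methoxyphenyl)-6-(trifluoromethylsulfonyloxy)-2,3-dihydrobenzofuran-3-yl]but-3-enoyl chloride | FC(F)(F)S(=O)(=O)Oc1cc(OC)c2c(c1)O[C@H](c1ccc(OC)cc1)[C@H]2C(=C)CC(=O)Cl
F3 | step 13 | (2R,3R)-3-(tert-butyldimethylsilyloxy)-2-(3,5-dimethoxyphenyl)-3-(4-methoxyphenyl)propanal | O=C[C@H](c1cc(OC)cc(OC)c1)[C@@H](O[Si](C)(C)C(C)(C)C)c1ccc(OC)cc1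
F4 | step 13 | (3R,4R)-1,1-dibromo-4-(tert-butyldimethylsilyloxy)-3-(3,5-dimethoxyphenyl)-4-(4-methoxyphenyl)but-1-ene | BrC(Br)=C[C@H](c1cc(OC)cc(OC)c1)[C@@H](O[Si](C)(C)C(C)(C)C)c1ccc(OC)cc1
F5 | step 13 | tert-butyl{[(1R,2R)-2-(3,5-dimethoxyphenyl)-1-(4-methoxyphenyl)but-3-yn-1-yl]oxy}dimethylsilane | C#C[C@H](c1cc(OC)cc(OC)c1)[C@@H](O[Si](C)(C)C(C)(C)C)c1ccc(OC)cc1
F6 | step 13 | lithium acetylide of F5 | [Li]C#C[C@H](c1cc(OC)cc(OC)c1)[C@@H](O[Si](C)(C)C(C)(C)C)c1ccc(OC)cc1
F7 | step 7 | N-{3-[(2S,3S)-4-methoxy-2-(4-methoxyphenyl)-6-(trifluoromethylsulfonyloxy)-2,3-dihydrobenzofuran-3-yl]cyclobut-2-en-1-ylidene}-N-methylmethanaminium trifluoromethanesulfonate | FC(F)(F)S(=O)(=O)Oc1cc(OC)c2c(c1)O[C@H](c1ccc(OC)cc1)[C@H]2C1=CC(=[N+](C)C)C1.[O-]S(=O)(=O)C(F)(F)F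
F0 | step 18 | none | none
F0 | step 19 | none | none
A1 | alternative 1 | 2,3-diaryl bis(benzofuran) with a (triisopropylsilyloxy)methyl group on C6 | CC(C)[Si](OCc1cc(OC)c2c(c1)oc(-c1ccc(OC)cc1)c2-c1cc(OC)c2c(c1)oc(-c1ccc(OC)cc1)c2-c1cc(OC)cc(OC)c1)(C(C)C)C(C)C
A2 | alternative 1 | 3-methoxy-2-[3-methoxy-4-(3,5-dimethoxybenzoyl)-5-(4-methoxybenzoyloxy)benzoyl]-5-[(triisopropylsilyloxy)methyl]phenyl 4-methoxybenzoate | CC(C)[Si](OCc1cc(OC)c(C(=O)c2cc(OC)c(C(=O)c3cc(OC)cc(OC)c3)c(OC(=O)c3ccc(OC)cc3)c2)c(OC(=O)c2ccc(OC)cc2)c1)(C(C)C)C(C)C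
A3 | alternative 2 | methyl (2S,3S)-4-methoxy-2-(4-methoxyphenyl)-6-(trifluoromethylsulfonyloxy)-2,3-dihydrobenzofuran-3-carboxylate (identical with 8) | FC(F)(F)S(=O)(=O)Oc1cc(OC)c2c(c1)O[C@H](c1ccc(OC)cc1)[C@H]2C(=O)OC
A4 | alternative 2 | (S)-5-methoxy-2-(4-methoxyphenyl)-4-oxochroman-7-yl trifluoromethanesulfonate (identical with 7) | COc1cc(OS(=O)(=O)C(F)(F)F)cc2O[C@H](c3ccc(OC)cc3)CC(=O)c12
A5 | alternative 3 | heptamethyl ether of the target | COc1ccc(/C=C/c2cc(OC)c3c(c2)O[C@H](c2ccc(OC)cc2)[C@H]3c2cc(OC)c3c(c2)O[C@H](c2ccc(OC)cc2)[C@H]3c2cc(OC)cc(OC)c2)cc1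
A6 | alternative 3 | trans-3-[(2S,3S)-3-(3,5-dimethoxyphenyl)-4-methoxy-2-(4-methoxyphenyl)-2,3-dihydrobenzofuran-6-yl]-2-(4-methoxyphenyl)-6-[(E)-4-methoxystyryl]-2,3-dihydro-4H-furo[3,2-c]pyran-4-one, configured as in the target | COc1ccc(/C=C/c2oc(=O)c3c(c2)O[C@H](c2ccc(OC)cc2)[C@H]3c2cc(OC)c3c(c2)O[C@H](c2ccc(OC)cc2)[C@H]3c2cc(OC)cc(OC)c2)cc1
A7 | alternative 3 | 1,1-dimethoxyethene | C=C(OC)OC
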